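## Retrosynthetic overview
1. The only ring of the target, the 1,2-dioxine, is closed last. C3–OOH and MeOH are added across the C6≡C7 alkyne of an acyclic (Z)-enynyl hydroperoxide (new Au(I) peroxyketalisation), and C6 is set by acid equilibration.
2. The (Z)-enyne comes from forming C5–C6 in a Pd-catalysed alkenyl–alkynyl Stille coupling of a C1–C5 (S,Z)-iodoalkenyl peroxide with a C6–C22 alkynylstannane.
3. The C1–C5 piece comes from TMS-propynal plus allyl (asymmetric allylboration, 3R carbinol). SN2 inversion with THP-OOH (from dihydropyran and H2O2) gives the 3S peroxide. The allyl group becomes CH2CO2Me and the alkyne becomes the Z-iodoalkene.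
4. The C6–C22 piece comes from propyne plus two 1-bromoheptane units, followed by alkyne zipper and stannylation.

Assumption: the SMILES is read as (3S,6S), with OMe and CH2CO2Me cis on the ring. The THP acetal carbon is an inconsequential epimer mixture wherever it occurs and is drawn without configuration. All peroxides are kept cold, in the dark, with a trace of BHT.

## Route

Step 1
Reactants: 1 3,4-dihydro-2H-pyran; 2 hydrogen peroxide
Product: 3 oxan-2-yl hydroperoxide (THP-OOH)
Conditions: 50% aq H2O2 (3 equiv), cat. H2SO4, 0 °C → rt; CH2Cl2 extraction, kept as a stock solution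
Reagents that add atoms: none
Why: Acid-catalysed Markovnikov addition of H2O2 to the enol ether (peroxyacetalisation) gives a masked hydroperoxide that carries both future ring oxygens; its acetal carbon is racemic and is lost in step 14.

Step 2
Reactants: 4 allylmagnesium bromide; 5 3-(trimethylsilyl)prop-2-ynal
Product: 8 (3R)-1-(trimethylsilyl)hex-5-en-1-yn-3-ol, via B-allyldiisopinocampheylborane 6 (not isolated), via borinate ester 7 (not isolated)
Conditions: (+)-Ipc2BOMe [from (−)-α-pinene], 4, Et2O, 0 °C → rt; 5, −78 °C; then HOCH2CH2NH2, rt, filter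
Reagents that add atoms: none
Why: Brown asymmetric allylboration through a chair Zimmerman–Traxler transition state delivers allyl to the Re face of the ynal and sets C3 as R (typically about 90% ee or better); the non-oxidative ethanolamine work-up spares the C–Si bond.

Step 3
Reactants: 8 (3R)-1-(trimethylsilyl)hex-5-en-1-yn-3-ol
Product: 9 (3R)-1-(trimethylsilyl)hex-5-en-1-yn-3-yl methanesulfonate
Conditions: MsCl, Et3N, CH2Cl2, −20 → 0 °C
Reagents that add atoms: methanesulfonyl chloride, CS(=O)(=O)Cl
Why: Mesylation (sulfonate ester formation) occurs at oxygen only, so the C3–O bond and the R configuration are untouched.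

Step 4
Reactants: 9 (3R)-mesylate; 3 oxan-2-yl hydroperoxide
Product: 11 2-{[(3S)-hex-5-en-1-yn-3-yl]peroxy}oxane, via silylated peroxide 10 (not isolated)
Conditions: 3 (2 equiv), CsOH·H2O (1.8 equiv), DMF, 0 °C, 3 h; then CsOH·H2O (0.5 equiv), rt, 30 min
Reagents that add atoms: none
Why: SN2 alkylation of a hydroperoxide anion (α-effect, weakly basic nucleophile) at the activated propargylic mesylate goes with inversion and turns 3R into 3S; hydroxide in wet DMF then protodesilylates the alkyne, so silylated and desilylated material converge on 11.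

Step 5
Reactants: 11 2-{[(3S)-hex-5-en-1-yn-3-yl]peroxy}oxane
Product: 13 (3S)-3-(oxan-2-ylperoxy)pent-4-ynoic acid, via peroxy aldehyde 12 (not isolated)
Conditions: O3, MeCN/H2O (9:1), 0 °C, stop at the Sudan III end point, N2 purge; then aq NaClO2 (2 equiv), 0 °C → rt
Reagents that add atoms: ozone, [O-][O+]=O; water, O; sodium chlorite, [Na+].[O-]Cl=O
Why: Ozonolysis in wet solvent (water traps the carbonyl oxide, so the aldehyde forms directly) is telescoped with a Pinnick–Lindgren chlorite oxidation in which the released H2O2 scavenges HOCl; the alkene reacts far faster than the alkyne, the peroxyacetal is inert, and C3 is not touched.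

Step 6
Reactants: 13 (3S)-3-(oxan-2-ylperoxy)pent-4-ynoic acid
Product: 14 methyl (3S)-3-(oxan-2-ylperoxy)pent-4-ynoate
Conditions: TMSCHN2 (1.2 equiv), PhMe/MeOH (4:1), 0 °C
Reagents that add atoms: (trimethylsilyl)diazomethane, C[Si](C)(C)C=[N+]=[N-]
Why: Diazoalkane O-methylation of the acid is neutral and avoids the base that would cause E1cB loss of the β-peroxide.

Step 7
Reactants: 14 methyl (3S)-3-(oxan-2-ylperoxy)pent-4-ynoate
Product: 15 methyl (3S)-5-iodo-3-(oxan-2-ylperoxy)pent-4-ynoate
Conditions: NIS (1.2 equiv), AgNO3 (10 mol %), acetone, rt, dark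
Reagents that add atoms: N-iodosuccinimide, O=C1CCC(=O)N1I
Why: Ag(I)-catalysed electrophilic iodination of the terminal alkyne (silver acetylide plus NIS) is neutral and leaves the ester, O–O bond and C3 alone.

Step 8
Reactants: 15 methyl (3S)-5-iodo-3-(oxan-2-ylperoxy)pent-4-ynoate
Product: 16 methyl (3S,4Z)-5-iodo-3-(oxan-2-ylperoxy)pent-4-enoate
Conditions: 2-nitrobenzenesulfonyl hydrazide (2.5 equiv), Et3N, THF/i-PrOH (1:1), rt, dark
Reagents that add atoms: none
Why: Diimide reduction transfers H2 in a concerted syn fashion to the iodoalkyne, which fixes the Z-iodoalkene; diimide does not reduce O–O bonds.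

Step 9
Reactants: 17 propyne; 18 1-bromoheptane
Product: 21 dec-1-yne, via 1,3-dilithiopropyne 19 (not isolated), via lithium dec-1-ynide 20 (not isolated)
Conditions: n-BuLi (2.1 equiv), TMEDA, Et2O/hexane, −78 °C → rt; 18 (0.9 equiv), −78 °C → rt; H2O; distillation
Reagents that add atoms: none
Why: SN2 alkylation of the propyne dianion takes place at its more reactive propargylic carbanion and leaves the acetylide end free.

Step 10
Reactants: 21 dec-1-yne; 18 1-bromoheptane
Product: 23 heptadec-8-yne, via sodium dec-1-ynide 22 (not isolated)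
Conditions: NaNH2 (1.05 equiv), liq. NH3/THF, −33 °C, 1 h; 18 (1.0 equiv), DMPU, cat. NaI, NH3 allowed to boil off, rt → 50 °C
Reagents that add atoms: none
Why: Classical acetylide alkylation (SN2 on a primary bromide) with the strongly nucleophilic sodium salt completes the 17-carbon chain, and any base-induced migration of the triple bond is harmless because step 11 moves it to the chain end anyway.

Step 11
Reactants: 23 heptadec-8-yne
Product: 25 heptadec-1-yne, via potassium heptadec-1-ynide 24 (not isolated)
Conditions: KH, H2N(CH2)3NH2 (KAPA, 4 equiv), 0 °C → rt; H2O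
Reagents that add atoms: none
Why: The alkyne zipper isomerisation is driven by irreversible formation of the terminal acetylide; migration to either chain end gives the same hydrocarbon.

Step 12
Reactants: 25 heptadec-1-yne
Product: 27 tributyl(heptadec-1-yn-1-yl)stannane, via lithium heptadec-1-ynide 26 (not isolated)
Conditions: n-BuLi, THF, −78 °C; Bu3SnCl, −78 °C → rt
Reagents that add atoms: tributyltin chloride, CCCC[Sn](Cl)(CCCC)CCCC
Why: Deprotonation and stannylation of the terminal alkyne gives the most reactive class of Stille partner, so the union can be run without amine base or copper.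

Step 13
Reactants: 16 methyl (3S,4Z)-5-iodo-3-(oxan-2-ylperoxy)pent-4-enoate; 27 tributyl(heptadec-1-yn-1-yl)stannane
Product: 28 methyl (3S,4Z)-3-(oxan-2-ylperoxy)docos-4-en-6-ynoate
Conditions: PdCl2(MeCN)2 (5 mol %), DMF, rt, dark, BHT
Reagents that add atoms: none
Why: Stille alkenyl–alkynyl cross-coupling (oxidative addition into C–I with retention, fast alkynyl transmetalation, reductive elimination) forms the C5–C6 bond that joins the two halves with the Z geometry kept; the neutral, phosphine-, amine- and copper-free medium spares the β-peroxy ester and the O–O bond.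

Step 14
Reactants: 28 methyl (3S,4Z)-3-(oxan-2-ylperoxy)docos-4-en-6-ynoate
Product: 32 methyl 2-[(3S,6S)-6-hexadecyl-6-methoxy-3,6-dihydro-1,2-dioxin-3-yl]acetate, via enynyl hydroperoxide 29 (not isolated), via alkylidene dioxine 30 (not isolated), via 6R epimer 31 (not isolated)
Conditions: Ph3PAuNTf2 (5 mol %), CSA (15 mol %), MeOH/CH2Cl2 (3:1), 3 Å MS, BHT, 0 °C → rt, dark; Et3N quench; SiO2 (any recovered 31 is resubmitted)
Reagents that add atoms: methanol, CO
Why: Proposed new method: acid methanolysis of the THP peroxyacetal frees the C3–OOH (29), and the cationic Au(I) π-acid (not a one-electron reductant, so no Fenton-type O–O cleavage) activates C6≡C7; the hydroperoxide adds 6-exo-dig at C6, the alkyne carbon whose developing cation is stabilised by the C4=C5 vinyl group, and fast protodeauration in the acidic protic medium gives 30, whose protonation at C7 gives a peroxycarbenium ion that MeOH traps as the methoxy peroxyketal (a MeOH-first addition to the alkyne funnels into the same cation); C3 is not involved and stays S, while C6 is set by acid equilibration toward the 6S isomer, which has a pseudoaxial, anomerically stabilised OMe and pseudoequatorial C16H33 and CH2CO2Me groups (only a modest preference, about 1–2:1, is expected, and 31 re-equilibrates through the same cation); the closest known reaction types are Au(I)- or Pd(II)-catalysed alkynol cycloisomerisation/ketalisation with MeOH and the acid-catalysed addition of hydroperoxides to enol ethers, and a hydroperoxide has not been used as the nucleophile in an alkyne ketalisation.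

## Compound list
1 | 3,4-dihydro-2H-pyran | C1=COCCC1 | starting material
2 | hydrogen peroxide | OO | starting material
3 | oxan-2-yl hydroperoxide | OOC1CCCCO1 | intermediate
4 | allylmagnesium bromide | C=CC[Mg]Br | starting material
5 | 3-(trimethylsilyl)prop-2-ynal | C[Si](C)(C)C#CC=O | starting material
6 | B-allyldiisopinocampheylborane from (−)-α-pinene | C=CCB([C@H]1C[C@H]2C[C@@H]([C@@H]1C)C2(C)C)[C@H]1C[C@H]2C[C@@H]([C@@H]1C)C2(C)C | intermediate
7 | (3R)-1-(trimethylsilyl)hex-5-en-1-yn-3-yl diisopinocampheylborinate | C[Si](C)(C)C#C[C@H](OB([C@H]1C[C@H]2C[C@@H]([C@@H]1C)C2(C)C)[C@H]1C[C@H]2C[C@@H]([C@@H]1C)C2(C)C)CC=C | intermediate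
8 | (3R)-1-(trimethylsilyl)hex-5-en-1-yn-3-ol | C[Si](C)(C)C#C[C@H](O)CC=C | intermediate
9 | (3R)-1-(trimethylsilyl)hex-5-en-1-yn-3-yl methanesulfonate | C[Si](C)(C)C#C[C@H](OS(C)(=O)=O)CC=C | intermediate
10 | trimethyl[(3S)-3-(oxan-2-ylperoxy)hex-5-en-1-yn-1-yl]silane | C[Si](C)(C)C#C[C@@H](OOC1CCCCO1)CC=C | intermediate
11 | 2-{[(3S)-hex-5-en-1-yn-3-yl]peroxy}oxane | C#C[C@@H](OOC1CCCCO1)CC=C | intermediate
12 | (3S)-3-(oxan-2-ylperoxy)pent-4-ynal | C#C[C@@H](OOC1CCCCO1)CC=O | intermediate
13 | (3S)-3-(oxan-2-ylperoxy)pent-4-ynoic acid | C#C[C@@H](OOC1CCCCO1)CC(=O)O | intermediate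
14 | methyl (3S)-3-(oxan-2-ylperoxy)pent-4-ynoate | C#C[C@@H](OOC1CCCCO1)CC(=O)OC | intermediate
15 | methyl (3S)-5-iodo-3-(oxan-2-ylperoxy)pent-4-ynoate | IC#C[C@@H](OOC1CCCCO1)CC(=O)OC | intermediate
16 | methyl (3S,4Z)-5-iodo-3-(oxan-2-ylperoxy)pent-4-enoate | I/C=C\[C@@H](OOC1CCCCO1)CC(=O)OC | intermediate
17 | propyne | CC#C | starting material
18 | 1-bromoheptane | CCCCCCCBr | starting material
19 | 1,3-dilithiopropyne | [Li]CC#C[Li] | intermediate
20 | lithium dec-1-ynide | CCCCCCCCC#C[Li] | intermediate
21 | dec-1-yne | CCCCCCCCC#C | intermediate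
22 | sodium dec-1-ynide | CCCCCCCCC#C[Na] | intermediate
23 | heptadec-8-yne | CCCCCCCC#CCCCCCCCC | intermediate
24 | potassium heptadec-1-ynide | CCCCCCCCCCCCCCCC#C[K] | intermediate
25 | heptadec-1-yne | CCCCCCCCCCCCCCCC#C | intermediate
26 | lithium heptadec-1-ynide | CCCCCCCCCCCCCCCC#C[Li] | intermediate
27 | tributyl(heptadec-1-yn-1-yl)stannane | CCCCCCCCCCCCCCCC#C[Sn](CCCC)(CCCC)CCCC | intermediate
28 | methyl (3S,4Z)-3-(oxan-2-ylperoxy)docos-4-en-6-ynoate | CCCCCCCCCCCCCCCC#C/C=C\[C@@H](OOC1CCCCO1)CC(=O)OC | intermediate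
29 | methyl (3S,4Z)-3-hydroperoxydocos-4-en-6-ynoate | CCCCCCCCCCCCCCCC#C/C=C\[C@@H](OO)CC(=O)OC | intermediate
30 | methyl 2-[(3S,6Z)-6-hexadecylidene-3,6-dihydro-1,2-dioxin-3-yl]acetate | CCCCCCCCCCCCCCC/C=C1\OO[C@@H](CC(=O)OC)C=C1 | intermediate
31 | methyl 2-[(3S,6R)-6-hexadecyl-6-methoxy-3,6-dihydro-1,2-dioxin-3-yl]acetate (6R epimer) | CCCCCCCCCCCCCCCC[C@]1(OC)C=C[C@H](CC(=O)OC)OO1 | intermediate
32 | methyl 2-[(3S,6S)-6-hexadecyl-6-methoxy-3,6-dihydro-1,2-dioxin-3-yl]acetate | CCCCCCCCCCCCCCCC[C@@]1(OC)C=C[C@H](CC(=O)OC)OO1 | target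

## Step count and risks
Total steps: 14. Longest linear sequence: 9 (steps 2, 3, 4, 5, 6, 7, 8, 13, 14). The chain branch contributes 4 steps before the union and the peroxide donor contributes 1.

**Step 14 (the new step).** There are three risks. The β-peroxy vinylgold intermediate may expel the O2 alkoxide to give an α-oxo gold carbene, with loss of the peroxide. The nucleophile may add at C7 instead of C6. The C6 ratio may stay near 1:1.

The fallback uses known chemistry only, sets out from 25 and 16, and comes back at 32. It gives up the alkyne as a ketone surrogate and makes the Z-γ-peroxy enone, whose free hydroperoxide closes on the ketone by itself. From 25, hydroboration with Cy2BH followed by NaBO3 oxidation gives heptadecanal F1. Pinnick oxidation gives heptadecanoic acid F2, and 1-chloro-N,N,2-trimethylpropenylamine gives heptadecanoyl chloride F3 under neutral conditions. From 16, hexamethylditin with PdCl2(MeCN)2 in NMP gives methyl (3S,4Z)-3-(oxan-2-ylperoxy)-5-(trimethylstannyl)pent-4-enoate F4. Acyl Stille coupling of F3 with F4 gives methyl (3S,4Z)-6-oxo-3-(oxan-2-ylperoxy)docos-4-enoate F5. Brief treatment with TsOH in MeOH removes the THP group. The hydroperoxide then adds to the ketone to give the dioxinol methyl 2-[(3S)-6-hexadecyl-6-hydroxy-3,6-dihydro-1,2-dioxin-3-yl]acetate F6. Continued TsOH/MeOH ketalisation gives 32, with 31 separated and re-equilibrated.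

**Step 4.** The CH2 next to the mesylate is allylic, so E2 to a conjugated dienyne can compete. SN2′ to an allenyl peroxide can also compete, and partial ionisation would erode the ee.

The fallback sets out from 8 and comes back at 13. It removes the activated β-hydrogens by cleaving the alkene before the displacement. Ozonolysis of 8 with NaBH4 work-up gives (3R)-5-(trimethylsilyl)pent-4-yne-1,3-diol F7. Selective primary silylation (TBDPSCl, imidazole) gives (3R)-1-[(tert-butyldiphenylsilyl)oxy]-5-(trimethylsilyl)pent-4-yn-3-ol F8. MsCl/Et3N then gives (3R)-1-[(tert-butyldiphenylsilyl)oxy]-5-(trimethylsilyl)pent-4-yn-3-yl methanesulfonate F9. Displacement with 3 and CsOH·H2O in DMF (inversion, with C-desilylation) gives tert-butyl{[(3S)-3-(oxan-2-ylperoxy)pent-4-yn-1-yl]oxy}diphenylsilane F10. TBAF buffered with AcOH gives (3S)-3-(oxan-2-ylperoxy)pent-4-yn-1-ol F11, and TEMPO/PhI(OAc)2 in MeCN/H2O oxidises it directly to 13.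

**Step 2.** The yield is not in doubt. However, every later step is stereospecific, so the ee of 8 is the ee of 32, and small ynals can give less than about 90% ee in allylborations.

The fallback sets out from 4 and 5 and comes back at 8. It separates C–C bond formation from stereocontrol. Direct Grignard addition of 4 to 5 gives racemic 1-(trimethylsilyl)hex-5-en-1-yn-3-ol F12. Buffered Dess–Martin oxidation gives 1-(trimethylsilyl)hex-5-en-1-yn-3-one F13, which is used without chromatography. Noyori asymmetric transfer hydrogenation with the (R,R)-TsDPEN–Ru(p-cymene) catalyst in i-PrOH gives 8 in high ee.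

## Further compounds
F1 | step 14 | heptadecanal | CCCCCCCCCCCCCCCCC=O
F2 | step 14 | heptadecanoic acid | CCCCCCCCCCCCCCCCC(=O)O
F3 | step 14 | heptadecanoyl chloride | CCCCCCCCCCCCCCCCC(=O)Cl
F4 | step 14 | methyl (3S,4Z)-3-(oxan-2-ylperoxy)-5-(trimethylstannyl)pent-4-enoate | C[Sn](C)(C)/C=C\[C@@H](OOC1CCCCO1)CC(=O)OC
F5 | step 14 | methyl (3S,4Z)-6-oxo-3-(oxan-2-ylperoxy)docos-4-enoate | CCCCCCCCCCCCCCCCC(=O)/C=C\[C@@H](OOC1CCCCO1)CC(=O)OC
F6 | step 14 | methyl 2-[(3S)-6-hexadecyl-6-hydroxy-3,6-dihydro-1,2-dioxin-3-yl]acetate | CCCCCCCCCCCCCCCCC1(O)C=C[C@H](CC(=O)OC)OO1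
F7 | step 4 | (3R)-5-(trimethylsilyl)pent-4-yne-1,3-diol | C[Si](C)(C)C#C[C@H](O)CCO
F8 | step 4 | (3R)-1-[(tert-butyldiphenylsilyl)oxy]-5-(trimethylsilyl)pent-4-yn-3-ol | C[Si](C)(C)C#C[C@H](O)CCO[Si](c1ccccc1)(c1ccccc1)C(C)(C)C
F9 | step 4 | (3R)-1-[(tert-butyldiphenylsilyl)oxy]-5-(trimethylsilyl)pent-4-yn-3-yl methanesulfonate | C[Si](C)(C)C#C[C@H](OS(C)(=O)=O)CCO[Si](c1ccccc1)(c1ccccc1)C(C)(C)C
F10 | step 4 | tert-butyl{[(3S)-3-(oxan-2-ylperoxy)pent-4-yn-1-yl]oxy}diphenylsilane | C#C[C@@H](OOC1CCCCO1)CCO[Si](c1ccccc1)(c1ccccc1)C(C)(C)C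
F11 | step 4 | (3S)-3-(oxan-2-ylperoxy)pent-4-yn-1-ol | C#C[C@@H](OOC1CCCCO1)CCO
F12 | step 2 | racemic 1-(trimethylsilyl)hex-5-en-1-yn-3-ol | C[Si](C)(C)C#CC(O)CC=C
F13 | step 2 | 1-(trimethylsilyl)hex-5-en-1-yn-3-one | C[Si](C)(C)C#CC(=O)CC=C
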